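**Retrosynthetic overview**
- The target is traced back, by ethyl ether cleavage, butyrylation at the single ring C–H (C1 of each ring) and desilylation, to a methylene-bridged bis(resorcinol monosilyl ether).
- Key disconnection: the C5–C6 and C3–C4 bonds of both rings are cut, which leads to 1,5-bis(triisopropylsilyloxy)penta-1,4-diyne and two molecules of 3-ethoxy-2-methylcyclobut-2-en-1-one (double Danheiser benzannulation).
- Feature used: in each ring the carbon carrying the bridging CH2 (C5) sits between two O-bearing carbons (C4, C6). The CH2, the two C5 atoms and the two C4–O atoms are therefore C3, C2/C4 and C1/C5 of an O-terminated penta-1,4-diyne. The ring edge C6(OH)–C1(H)–C2(O)–C3(CH3) is C1–C4–C3–C2 of the cyclobutenone.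
- The bis(siloxyalkyne) comes from penta-1,4-diyne (propargyl bromide plus ethynylmagnesium bromide) by acetylide oxidation and O-silylation. The cyclobutenone comes from dichloroketene and 1-ethoxyprop-1-yne, followed by dechlorination.
- Ring order: the two benzene rings are the only rings and are closed one after the other in the same flask in the key step.

Key step: step 5

Remark: the target has no stereocentre and is treated as the aromatic triphenol tautomer drawn. Volatile penta-1,4-diyne is assumed to be handled as a dried, titrated THF solution.

**Step 1**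
Reactants: 1 1-ethoxyprop-1-yne; 2 trichloroacetyl chloride
Product: 4 4,4-dichloro-3-ethoxy-2-methylcyclobut-2-en-1-one, via dichloroketene 3 (not isolated)
Conditions: Zn–Cu couple, Et2O/DME, 0 °C → rt (slow addition of 2)
Reagents that add atoms: none
Why: Zinc dechlorination of 2 releases dichloroketene, whose carbonyl carbon bonds to the nucleophilic methyl-bearing carbon of the ynol ether in a ketene–alkyne [2+2] cycloaddition, which places ethoxy at C3 and methyl at C2.

**Step 2**
Reactants: 4 4,4-dichloro-3-ethoxy-2-methylcyclobut-2-en-1-one
Product: 5 3-ethoxy-2-methylcyclobut-2-en-1-one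
Conditions: Zn dust, AcOH, TMEDA, EtOH, 0 °C → rt
Reagents that add atoms: none
Why: Zinc-mediated reductive dechlorination of an α,α-dichloroketone (two rounds of zinc enolate formation and protonation) under amine-buffered conditions that should spare the vinylogous ester from hydrolysis.

**Step 3**
Reactants: 6 propargyl bromide (3-bromoprop-1-yne); 7 ethynylmagnesium bromide
Product: 8 penta-1,4-diyne
Conditions: CuCl (5 mol %), THF, 20 → 50 °C; aqueous NH4Cl; distilled and kept cold as a dried THF solution
Reagents that add atoms: none
Why: Copper-catalysed propargylation of an alkynyl Grignard reagent is the standard SN2 entry to skipped diynes and keeps the product away from strong base.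

**Step 4**
Reactants: 8 penta-1,4-diyne
Product: 11 1,5-bis(triisopropylsilyloxy)penta-1,4-diyne, via dilithium diacetylide 9 (not isolated), via dilithium bis-ynolate 10 (not isolated)
Conditions: LiN(SiMe3)2 (4.4 equiv), t-BuOOH (2.2 equiv, in decane), THF, −78 → 0 °C; then iPr3SiOTf (2.5 equiv), −78 → 0 °C; pentane, filtration through Et3N-deactivated silica
Reagents that add atoms: tert-butyl hydroperoxide CC(C)(C)OO; triisopropylsilyl trifluoromethanesulfonate CC(C)[Si](OS(=O)(=O)C(F)(F)F)(C(C)C)C(C)C
Why: Julia-type oxidation of the lithium acetylides by LiOOtBu gives lithium ynolates, which the bulky silyl triflate should trap on oxygen, while the hindered amide base and low temperature should leave the doubly propargylic CH2 untouched.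

**Step 5**
Reactants: 11 1,5-bis(triisopropylsilyloxy)penta-1,4-diyne; 5 3-ethoxy-2-methylcyclobut-2-en-1-one (3 equiv)
Product: 14 bis[4-ethoxy-2-hydroxy-5-methyl-6-(triisopropylsilyloxy)phenyl]methane, via vinylketene 12 (not isolated), via mono-annulated phenol 13 (not isolated)
Conditions: degassed toluene, sealed tube, Ar, 80 → 110 °C
Reagents that add atoms: none
Why: Proposed new method: heating should convert 5 by conrotatory 4π ring opening into vinylketene 12, which adds across one ynol ether in a [2+2] cycloaddition (ketene carbon to the CH2-bearing alkyne carbon, methyl-bearing carbon to the O-bearing alkyne carbon); the 4-vinylcyclobutenone so formed opens (4π) to a dienylketene that cyclises and enolises to phenol 13, and the same sequence at the second ynol ether should give 14. The closest known reaction type is the Danheiser benzannulation of cyclobutenones with trialkylsiloxyalkynes to resorcinol monosilyl ethers; new here are the 3-alkoxy substituent on the cyclobutenone, the skipped bis(ynol ether) and the twofold use within one molecule. Each benzene ring is closed by 6π electrocyclisation of the dienylketene, which joins the ketene carbon to the former cyclobutenone CH2, followed by tautomerisation of the cyclohexadienone. No stereocentre is created. The step needs one regiochemistry in the [2+2] event, and the oxygen-induced polarisation of the siloxyalkyne (nucleophilic β-carbon, electrophilic ketene carbon) should secure it, so that the three oxygens of each ring come out mutually meta, with the bridge carbon flanked by OH and OSi and the methyl carbon flanked by OSi and OEt. It also needs the CH2 between the two alkynes to resist prototropic shift to an allene, which the base-free thermal medium and the non-migrating iPr3Si groups should ensure, with excess 5 driving the second annulation.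

**Step 6**
Reactants: 14 bis[4-ethoxy-2-hydroxy-5-methyl-6-(triisopropylsilyloxy)phenyl]methane
Product: 15 2,2'-methylenebis(5-ethoxy-4-methylbenzene-1,3-diol)
Conditions: Bu4NF, AcOH, THF, 0 °C
Reagents that add atoms: none
Why: Fluoride-induced cleavage of the aryl silyl ethers (driven by Si–F bond formation), buffered with acetic acid so that the electron-rich phenoxides are not left open to air oxidation.

**Step 7**
Reactants: 15 2,2'-methylenebis(5-ethoxy-4-methylbenzene-1,3-diol); 16 butanoyl chloride (2.4 equiv)
Product: 17 bis(3-butanoyl-4-ethoxy-2,6-dihydroxy-5-methylphenyl)methane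
Conditions: AlCl3 (excess), CH2Cl2/MeNO2, 0 °C → rt; aqueous HCl
Reagents that add atoms: none
Why: Friedel–Crafts acylation of a phloroglucinol-type ring can only occur at the single unsubstituted carbon of each ring (ortho to OH and OEt, para to OH), and the product is held as a deactivated aluminium chelate of the o-hydroxy ketone.

**Step 8**
Reactants: 17 bis(3-butanoyl-4-ethoxy-2,6-dihydroxy-5-methylphenyl)methane
Product: 18 methylene-bis-methylphlorobutyrophenone
Conditions: BBr3 (excess), CH2Cl2, −78 °C → rt; H2O
Reagents that add atoms: none
Why: Lewis-acid dealkylation of aryl ethyl ethers by BBr3 (bromide SN2 on the boron-activated ether, helped by the adjacent chelating ketone) on rings that are now fully substituted and acyl-deactivated, so that any acid-induced bridge exchange would be degenerate.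

**Compound list**
1 | 1-ethoxyprop-1-yne | CCOC#CC | starting material
2 | trichloroacetyl chloride | ClC(=O)C(Cl)(Cl)Cl | starting material
3 | dichloroketene | ClC(Cl)=C=O | intermediate
4 | 4,4-dichloro-3-ethoxy-2-methylcyclobut-2-en-1-one | CCOC1=C(C)C(=O)C1(Cl)Cl | intermediate
5 | 3-ethoxy-2-methylcyclobut-2-en-1-one | CCOC1=C(C)C(=O)C1 | intermediate
6 | propargyl bromide (3-bromoprop-1-yne) | BrCC#C | starting material
7 | ethynylmagnesium bromide | C#C[Mg]Br | starting material
8 | penta-1,4-diyne | C#CCC#C | intermediate
9 | dilithium penta-1,4-diyne-1,5-diide (dilithium diacetylide) | [Li]C#CCC#C[Li] | intermediate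
10 | dilithium penta-1,4-diyne-1,5-bis(olate) (dilithium bis-ynolate) | [Li]OC#CCC#CO[Li] | intermediate
11 | 1,5-bis(triisopropylsilyloxy)penta-1,4-diyne | CC(C)[Si](OC#CCC#CO[Si](C(C)C)(C(C)C)C(C)C)(C(C)C)C(C)C | intermediate
12 | 3-ethoxy-2-methylbuta-1,3-dien-1-one (vinylketene) | C=C(OCC)C(C)=C=O | intermediate
13 | 5-ethoxy-4-methyl-3-(triisopropylsilyloxy)-2-[3-(triisopropylsilyloxy)prop-2-yn-1-yl]phenol | Oc1cc(OCC)c(C)c(O[Si](C(C)C)(C(C)C)C(C)C)c1CC#CO[Si](C(C)C)(C(C)C)C(C)C | intermediate
14 | bis[4-ethoxy-2-hydroxy-5-methyl-6-(triisopropylsilyloxy)phenyl]methane | Oc1cc(OCC)c(C)c(O[Si](C(C)C)(C(C)C)C(C)C)c1Cc1c(O)cc(OCC)c(C)c1O[Si](C(C)C)(C(C)C)C(C)C | intermediate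
15 | 2,2'-methylenebis(5-ethoxy-4-methylbenzene-1,3-diol) | Oc1cc(OCC)c(C)c(O)c1Cc1c(O)cc(OCC)c(C)c1O | intermediate
16 | butanoyl chloride | CCCC(=O)Cl | starting material
17 | bis(3-butanoyl-4-ethoxy-2,6-dihydroxy-5-methylphenyl)methane | CCCC(=O)c1c(O)c(Cc2c(O)c(C)c(OCC)c(C(=O)CCC)c2O)c(O)c(C)c1OCC | intermediate
18 | methylene-bis-methylphlorobutyrophenone, bis(3-butanoyl-2,4,6-trihydroxy-5-methylphenyl)methane | CCCC(=O)c1c(O)c(C)c(O)c(Cc2c(O)c(C)c(O)c(C(=O)CCC)c2O)c1O | target

**Totals**
Total step count: 8. Longest linear sequence: 6 steps (steps 3, 4, 5, 6, 7, 8; the branch through steps 1, 2, 5, 6, 7, 8 is equally long).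

**Steps most likely to fail**

Step 5 (proposed new method). Four processes could defeat it:
- Ring opening of the push–pull cyclobutenone may be slow, so that 11 degrades before it is intercepted.
- The OH of the first-formed phenol 13 may add across its own neighbouring ynol ether (six-membered closure) faster than the second annulation.
- Product phenol may capture 12 as an aryl ester.
- The skipped diyne may undergo prototropic shift to an allene.

Fallback, with known chemistry and without annulative ring construction: it sets out from butanoyl chloride 16. This acylates commercial 2-methylbenzene-1,3,5-triol F1 (AlCl3, CH2Cl2/MeNO2, Friedel–Crafts) to 1-(2,4,6-trihydroxy-3-methylphenyl)butan-1-one F2. Two molecules of F2 are then joined through their only free ring carbon with aqueous formaldehyde and KOH (0 °C → rt), and the route is rejoined at the target 18.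

Step 4. The second acetylide oxidation may stall on a poorly soluble dilithium species, and base may shift the doubly propargylic CH2, giving mono-ynol ether and isomerised material. The fallback functionalises one terminus at a time. It sets out from propargyl bromide 6 and returns at 11:
- 6 is coupled with [(trimethylsilyl)ethynyl]magnesium bromide (CuCl, THF) to trimethyl(penta-1,4-diyn-1-yl)silane F3.
- LiN(SiMe3)2 and t-BuOOH convert F3 into lithium 5-(trimethylsilyl)penta-1,4-diyn-1-olate F4, which is silylated in the same flask with iPr3SiOTf to trimethyl{5-[tri(propan-2-yl)silyloxy]penta-1,4-diyn-1-yl}silane F5.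
- K2CO3 in MeOH at 0 °C removes the C-silyl group to give (penta-1,4-diyn-1-yloxy)tri(propan-2-yl)silane F6.
- A second oxidation gives lithium 5-[tri(propan-2-yl)silyloxy]penta-1,4-diyn-1-olate F7, and iPr3SiOTf converts it into 11.

Step 7. Acid-induced scission or transalkylation of the electron-rich diarylmethane (ipso attack at the bridge carbon) and O-acylation in place of C-acylation may erode the step. The fallback is an acid-free O→C acyl shift. It sets out from 14 (before desilylation) and returns at 17:
- 14 is esterified with butanoyl chloride 16 (Et3N, DMAP, CH2Cl2) to methylenebis[5-ethoxy-4-methyl-3-(triisopropylsilyloxy)-2,1-phenylene] dibutanoate F8.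
- Photo-Fries rearrangement (hν 254 nm, degassed cyclohexane) can deliver the acyl group only to the single open ortho position, giving bis[3-butanoyl-4-ethoxy-2-hydroxy-5-methyl-6-(triisopropylsilyloxy)phenyl]methane F9.
- Bu4NF/AcOH in THF then gives 17.

**Further compounds**
F1 | step 5 | 2-methylbenzene-1,3,5-triol | Cc1c(O)cc(O)cc1O
F2 | step 5 | 1-(2,4,6-trihydroxy-3-methylphenyl)butan-1-one | CCCC(=O)c1c(O)cc(O)c(C)c1O
F3 | step 4 | trimethyl(penta-1,4-diyn-1-yl)silane | C[Si](C)(C)C#CCC#C
F4 | step 4 | lithium 5-(trimethylsilyl)penta-1,4-diyn-1-olate | C[Si](C)(C)C#CCC#CO[Li]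
F5 | step 4 | trimethyl{5-[tri(propan-2-yl)silyloxy]penta-1,4-diyn-1-yl}silane | C[Si](C)(C)C#CCC#CO[Si](C(C)C)(C(C)C)C(C)C
F6 | step 4 | (penta-1,4-diyn-1-yloxy)tri(propan-2-yl)silane | C#CCC#CO[Si](C(C)C)(C(C)C)C(C)C
F7 | step 4 | lithium 5-[tri(propan-2-yl)silyloxy]penta-1,4-diyn-1-olate | [Li]OC#CCC#CO[Si](C(C)C)(C(C)C)C(C)C
F8 | step 7 | methylenebis[5-ethoxy-4-methyl-3-(triisopropylsilyloxy)-2,1-phenylene] dibutanoate | CCCC(=O)Oc1cc(OCC)c(C)c(O[Si](C(C)C)(C(C)C)C(C)C)c1Cc1c(OC(=O)CCC)cc(OCC)c(C)c1O[Si](C(C)C)(C(C)C)C(C)C
F9 | step 7 | bis[3-butanoyl-4-ethoxy-2-hydroxy-5-methyl-6-(triisopropylsilyloxy)phenyl]methane | CCCC(=O)c1c(O)c(Cc2c(O)c(C(=O)CCC)c(OCC)c(C)c2O[Si](C(C)C)(C(C)C)C(C)C)c(O[Si](C(C)C)(C(C)C)C(C)C)c(C)c1OCC
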